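**Plan**
- Retrosynthesis: the O2'–benzyl and O3–methyl bonds are cut first, then the O1–C2 bond of ring C (contracting the pyranone to the spiro-oxirane of an aurone), then the oxirane oxygen, the exocyclic C=C bond (aldol) and the O1–CH2 bond of the benzofuranone.
- Forward: ring A comes with acetophenone 4; the furanone is closed by side-chain bromination and O-alkylation; ring B is joined by aldol condensation with benzylated aldehyde 3; the aurone is epoxidised; BF3·OEt2 expands the furanone to ring C; O-methylation and hydrogenolysis finish.
- Enabling feature: O1, C2, C3 with its oxygen and C4 of ring C are an isomer of an aurone spiro-epoxide, and the 2'-, 4'- and 5'-oxygens of ring B stabilise positive charge at C2, the carbon that must receive O1.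
- Stereochemistry: the target is achiral; the Z geometry of the aurone is thermodynamic, and the two racemic oxirane centres are erased in the ring expansion.

Key step: step 6

Remark: epoxide 9 is racemic and its SMILES shows one enantiomer of the diastereomer with the aryl group cis to O1; transient 7 (diastereomer mixture) and 10 (racemic) are drawn without configuration.

**Route**

Step 1
Reactants: 1 2-hydroxy-4,5-dimethoxybenzaldehyde; 2 benzyl bromide
Product: 3 2-(benzyloxy)-4,5-dimethoxybenzaldehyde
Conditions: K2CO3, DMF, 60 °C
Reagents that add atoms: none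
Why: Williamson ether synthesis, in which the phenoxide (acidified by the ortho formyl group) displaces bromide from the benzylic halide by SN2 and no other nucleophilic site is present.

Step 2
Reactants: 4 2'-hydroxy-3',4'-dimethoxyacetophenone
Product: 5 2-bromo-1-(2-hydroxy-3,4-dimethoxyphenyl)ethan-1-one
Conditions: CuBr2 (2 equiv), EtOAc–CHCl3, reflux
Reagents that add atoms: copper dibromide CuBr2, [Cu+2].[Br-].[Br-]
Why: Selective side-chain α-bromination of an aryl methyl ketone by heterogeneous divalent copper bromide through the copper-bound enol, a method that normally leaves the hydrogen-bonded phenol ring of 2-hydroxyacetophenones unbrominated.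

Step 3
Reactants: 5 2-bromo-1-(2-hydroxy-3,4-dimethoxyphenyl)ethan-1-one
Product: 6 6,7-dimethoxybenzofuran-3(2H)-one
Conditions: NaOAc, EtOH, reflux
Reagents that add atoms: none
Why: Intramolecular Williamson O-alkylation (5-exo-tet), in which the phenoxide displaces the primary α-keto bromide while the weak base is unlikely to trigger self-condensation of the product.

Step 4
Reactants: 6 6,7-dimethoxybenzofuran-3(2H)-one; 3 2-(benzyloxy)-4,5-dimethoxybenzaldehyde
Product: 8 (Z)-2-[2-(benzyloxy)-4,5-dimethoxybenzylidene]-6,7-dimethoxybenzofuran-3(2H)-one, via aldol adduct 7 (not isolated)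
Conditions: neutral Al2O3, CH2Cl2, rt
Reagents that add atoms: none
Why: Aldol condensation in which the acidic C2 methylene (α to the ketone and to O1) adds to the aldehyde and the adduct dehydrates to the conjugated aurone, the Z isomer (aryl cis to O1, away from the C3 carbonyl) being the thermodynamic product.

Step 5
Reactants: 8 (Z)-2-[2-(benzyloxy)-4,5-dimethoxybenzylidene]-6,7-dimethoxybenzofuran-3(2H)-one
Product: 9 rac-(2R*,3'R*)-3'-[2-(benzyloxy)-4,5-dimethoxyphenyl]-6,7-dimethoxy-3H-spiro[benzofuran-2,2'-oxiran]-3-one (aryl cis to O1)
Conditions: 30% aq. H2O2, 2 M aq. NaOH (substoichiometric), MeOH–THF, 0 °C; crude product used directly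
Reagents that add atoms: hydrogen peroxide, OO
Why: Weitz–Scheffer nucleophilic epoxidation of the enone, in which hydroperoxide adds to the benzylic β-carbon and the enolate closes on oxygen with loss of hydroxide, giving both new stereocentres as a racemate whose relative configuration is expected to follow the Z alkene and is in any case irrelevant because both centres vanish in step 6.

Step 6
Reactants: 9 rac-(2R*,3'R*)-3'-[2-(benzyloxy)-4,5-dimethoxyphenyl]-6,7-dimethoxy-3H-spiro[benzofuran-2,2'-oxiran]-3-one
Product: 11 2-[2-(benzyloxy)-4,5-dimethoxyphenyl]-3-hydroxy-7,8-dimethoxy-4H-chromen-4-one, via 2-arylchromane-3,4-dione 10 (not isolated)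
Conditions: BF3·OEt2 (0.3 equiv), CH2Cl2, −20 to 0 °C; aq. NaHCO3 quench
Reagents that add atoms: none
Why: BF3 coordinates the oxirane oxygen and the C–O bond at the benzylic carbon ionises to a cation delocalised onto the 2'- and 4'-oxygens of ring B, leaving the boron-bound oxygen on the spiro carbon as a hemiketal alkoxide. This hemiketal collapses to the C3 ketone of a 1,2-diketone and releases the ring A aryloxy oxygen, which bonds to the cationic carbon (overall a 1,2-shift of O1 from the spiro carbon to the benzylic carbon), so that the O1–C2 bond of ring C forms and the furanone expands to dione 10, which enolises to the chelated flavonol 11. The closest known reaction type is the Lewis-acid rearrangement of α,β-epoxy ketones (semipinacol or Meinwald type), here in its known form as the acid-induced ring expansion of aurone epoxides to 3-hydroxyflavones. Ring C closes by attack of the phenolic oxygen on the trigonal cationic carbon whose π-system (ring B) lies outside the new ring, a 6-exo-trig closure that becomes a 1,2-shift through a bridged oxonium ion if the events are concerted. No stereocentre is created and both oxirane centres are destroyed, so the configuration of 9 does not matter. The step needs C–O cleavage at the benzylic carbon (not the spiro carbon) and migration of oxygen (not of the C3 acyl carbon); the first is secured by the ortho and para oxygen donors of ring B set against the carbonyl-destabilised spiro position, the second by the lone pair on O1 and the leaving-group ability of the aryloxide, which should let the hemiketal fragment faster than the acyl group can shift.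

Step 7
Reactants: 11 2-[2-(benzyloxy)-4,5-dimethoxyphenyl]-3-hydroxy-7,8-dimethoxy-4H-chromen-4-one
Product: 12 2-[2-(benzyloxy)-4,5-dimethoxyphenyl]-3,7,8-trimethoxy-4H-chromen-4-one
Conditions: MeI, K2CO3, acetone, reflux
Reagents that add atoms: iodomethane, CI
Why: Williamson O-methylation of the acidic 3-hydroxyl (an enol hydrogen-bonded to the C4 carbonyl), which is the only free hydroxyl because the 2'-oxygen is benzylated.

Step 8
Reactants: 12 2-[2-(benzyloxy)-4,5-dimethoxyphenyl]-3,7,8-trimethoxy-4H-chromen-4-one
Product: 13 2-(2-hydroxy-4,5-dimethoxyphenyl)-3,7,8-trimethoxy-4H-chromen-4-one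
Conditions: H2 (1 atm), 10% Pd/C, EtOAc–MeOH, rt
Reagents that add atoms: none
Why: Catalytic hydrogenolysis of an aryl benzyl ether over Pd/C at ambient pressure, under which the tetrasubstituted C2=C3 bond of the 3-methoxychromone and the methyl ethers are expected to stay intact.

**Compound list**
1 | 2-hydroxy-4,5-dimethoxybenzaldehyde | COc1cc(O)c(C=O)cc1OC | starting material
2 | benzyl bromide | BrCc1ccccc1 | starting material
3 | 2-(benzyloxy)-4,5-dimethoxybenzaldehyde | COc1cc(OCc2ccccc2)c(C=O)cc1OC | intermediate
4 | 2'-hydroxy-3',4'-dimethoxyacetophenone | CC(=O)c1ccc(OC)c(OC)c1O | starting material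
5 | 2-bromo-1-(2-hydroxy-3,4-dimethoxyphenyl)ethan-1-one | O=C(CBr)c1ccc(OC)c(OC)c1O | intermediate
6 | 6,7-dimethoxybenzofuran-3(2H)-one | O=C1COc2c1ccc(OC)c2OC | intermediate
7 | 2-{[2-(benzyloxy)-4,5-dimethoxyphenyl](hydroxy)methyl}-6,7-dimethoxybenzofuran-3(2H)-one (aldol adduct, diastereomer mixture, not isolated) | O=C1C(C(O)c2cc(OC)c(OC)cc2OCc2ccccc2)Oc2c1ccc(OC)c2OC | intermediate
8 | (Z)-2-[2-(benzyloxy)-4,5-dimethoxybenzylidene]-6,7-dimethoxybenzofuran-3(2H)-one | O=C1c2ccc(OC)c(OC)c2O/C1=C\c1cc(OC)c(OC)cc1OCc1ccccc1 | intermediate
9 | rac-(2R*,3'R*)-3'-[2-(benzyloxy)-4,5-dimethoxyphenyl]-6,7-dimethoxy-3H-spiro[benzofuran-2,2'-oxiran]-3-one (aryl cis to O1; one enantiomer drawn) | O=C1c2ccc(OC)c(OC)c2O[C@]12O[C@H]2c1cc(OC)c(OC)cc1OCc1ccccc1 | intermediate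
10 | 2-[2-(benzyloxy)-4,5-dimethoxyphenyl]-7,8-dimethoxychromane-3,4-dione (racemic, not isolated) | O=C1C(=O)c2ccc(OC)c(OC)c2OC1c1cc(OC)c(OC)cc1OCc1ccccc1 | intermediate
11 | 2-[2-(benzyloxy)-4,5-dimethoxyphenyl]-3-hydroxy-7,8-dimethoxy-4H-chromen-4-one | COc1cc(OCc2ccccc2)c(-c2oc3c(OC)c(OC)ccc3c(=O)c2O)cc1OC | intermediate
12 | 2-[2-(benzyloxy)-4,5-dimethoxyphenyl]-3,7,8-trimethoxy-4H-chromen-4-one | COc1cc(OCc2ccccc2)c(-c2oc3c(OC)c(OC)ccc3c(=O)c2OC)cc1OC | intermediate
13 | 2-(2-hydroxy-4,5-dimethoxyphenyl)-3,7,8-trimethoxy-4H-chromen-4-one (CID10548300) | COc1cc(O)c(-c2oc3c(OC)c(OC)ccc3c(=O)c2OC)cc1OC | target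

**Count**
Total steps: 8. Longest linear sequence: 7 steps (4 to 13, steps 2 to 8); the aldehyde branch (step 1) joins at step 4.

**Steps most likely to fail**

Step 6. The migrating group may change: the C3 acyl carbon instead of O1 may shift to the benzylic cation, which would expand the ring towards a 3-aryl-4-hydroxycoumarin skeleton. The Lewis acid may also strip the benzyl group, or be sequestered by the chelating product so that turnover stalls. The fallback sets out from 9 and removes the free cation. Anhydrous HCl (Et2O–1,4-dioxane, 0 °C) should open the oxirane at the benzylic carbon to the chlorohydrin 2-{[2-(benzyloxy)-4,5-dimethoxyphenyl](chloro)methyl}-2-hydroxy-6,7-dimethoxybenzofuran-3(2H)-one F1 (diastereomer mixture). NaOH in aqueous MeOH at room temperature then deprotonates the hemiketal, which opens to the 1,2-diketone phenoxide; this displaces chloride in a 6-exo-tet closure to dione 10, and enolisation returns the route at 11 after acidic work-up.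

Step 5. Conjugate addition of hydroperoxide may be slow on an enone deactivated by the electron-rich ring B, and the alkaline medium may open or cleave the spiro-epoxide before it can be isolated. The fallback sets out from 8 and reverses the polarity of the oxidant. Dimethyldioxirane in acetone at 0 °C transfers oxygen electrophilically and in a concerted way under neutral, anhydrous conditions. Evaporation of the volatiles returns the route at 9 without exposure to base or silica; no new compound arises on this path (F0).

Step 2. Bromination may go to the activated ring A (C5', para to the phenol) or twice on the methyl group instead of once on the side chain. The fallback sets out from 4 and 3 and avoids both halogenation and the benzofuranone. Claisen–Schmidt condensation (KOH, EtOH, room temperature) should give (E)-3-[2-(benzyloxy)-4,5-dimethoxyphenyl]-1-(2-hydroxy-3,4-dimethoxyphenyl)prop-2-en-1-one F2. Oxidative cyclisation of this 2'-hydroxychalcone with Hg(OAc)2 in pyridine at reflux (5-exo attack of the phenol on the mercury-activated α-carbon, then loss of mercury) returns the route at aurone 8, bypassing 5 and 6.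

**Further compounds**
F1 | step 6 | 2-{[2-(benzyloxy)-4,5-dimethoxyphenyl](chloro)methyl}-2-hydroxy-6,7-dimethoxybenzofuran-3(2H)-one (diastereomer mixture) | O=C1c2ccc(OC)c(OC)c2OC1(O)C(Cl)c1cc(OC)c(OC)cc1OCc1ccccc1
F0 | step 5 | none | none
F2 | step 2 | (E)-3-[2-(benzyloxy)-4,5-dimethoxyphenyl]-1-(2-hydroxy-3,4-dimethoxyphenyl)prop-2-en-1-one | O=C(/C=C/c1cc(OC)c(OC)cc1OCc1ccccc1)c1ccc(OC)c(OC)c1O
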